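**Retrosynthetic overview**
- Hansfordiol E ⇐ double O-demethylation of its resorcinol dimethyl ether.
- C8=C9 (Z) ⇐ Z-selective cross-metathesis of an aryl-nonene with (S)-dec-9-en-2-ol.
- C16–O bond and the only stereocentre ⇐ a new catalytic enantioselective Markovnikov mono-hydration of deca-1,9-diene.
- Benzylic C1–C2 bond ⇐ Cu-catalysed coupling of 3,5-dimethoxybenzyl bromide with oct-7-enyl Grignard.
- No ring is formed; the arene is bought with the benzyl bromide.

Assumption: the target is 5-[(8Z,16S)-16-hydroxyheptadec-8-en-1-yl]benzene-1,3-diol as read from the SMILES, and the enantiomer of the new catalyst Co-1 is chosen so that the (S)-carbinol is formed.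

Co-1 is a proposed C2-symmetric Co(II)–salen built on trans-cyclohexane-1,2-diamine, with 3,3'-bis(2,4,6-triisopropylphenyl) and 5,5'-di-tert-butyl salicylidene arms.

Step 1
Reactants: 1 deca-1,9-diene
Product: 2 (S)-dec-9-en-2-ol
Conditions: 1 (5 equiv), H2O (10 equiv), the appropriate enantiomer of Co-1 (5 mol%), 1-fluoro-2,4,6-trimethylpyridinium triflate (1.0 equiv, limiting), (HMe2Si)2O (0.6 equiv), acetone, 0 °C; excess 1 distilled off and reused
Reagents that add atoms: water, O
Why: Proposed new method: enantioselective Markovnikov mono-hydration of an unactivated terminal alkene with water as the oxygen nucleophile. The N–F salt oxidises Co-1 to Co(III)–F and the silane converts it to Co(III)–H; hydrogen-atom transfer to a terminal CH2 gives the secondary C2 radical, which is captured reversibly as alkyl–Co(III); one-electron oxidation gives an electrophilic alkyl–Co(IV), and water displaces cobalt with inversion inside the ligand pocket. Because Co–C homolysis keeps the two diastereomeric alkylcobalt species in equilibrium, the aryl walls (which accept CH3 but not the heptenyl chain) should channel substitution through one of them and set C2 as S. The fivefold excess of diene suppresses dihydration. Closest known reaction type: Mukaiyama hydration and Co(salen) hydrogen-atom-transfer/radical–polar-crossover hydroalkoxylation, enantioselective so far in ring-forming cases.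

Step 2
Reactants: 3 8-bromooct-1-ene; 4 1-(bromomethyl)-3,5-dimethoxybenzene
Product: 6 1,3-dimethoxy-5-(non-8-en-1-yl)benzene, via oct-7-enylmagnesium bromide 5 (not isolated)
Conditions: 3 (1.2 equiv), Mg, THF, rt; then 4, Li2CuCl4 (3 mol%), THF, −78 °C → rt
Reagents that add atoms: none
Why: Kochi-type Cu-catalysed Grignard cross-coupling: the alkylcuprate from 5 displaces the reactive benzylic bromide of 4, while the terminal alkene and aryl ethers are inert; no stereocentre is involved.

Step 3
Reactants: 2 (S)-dec-9-en-2-ol; 6 1,3-dimethoxy-5-(non-8-en-1-yl)benzene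
Product: 7 (2S,9Z)-17-(3,5-dimethoxyphenyl)heptadec-9-en-2-ol
Conditions: 2 (1.0 equiv), 6 (2.0 equiv), cyclometalated Z-selective Ru nitrato catalyst (N-adamantyl/N-2,6-diisopropylphenyl NHC, 3 mol%), THF, 35 °C, static vacuum
Reagents that add atoms: none
Why: Z-selective olefin cross-metathesis: the chelated NHC enforces a side-bound, syn-disubstituted metallacyclobutane, giving the Z alkene; the free secondary alcohol is tolerated, ethene loss drives the reaction, and C2 is untouched.

Step 4
Reactants: 7 (2S,9Z)-17-(3,5-dimethoxyphenyl)heptadec-9-en-2-ol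
Product: 8 Hansfordiol E, 5-[(8Z,16S)-16-hydroxyheptadec-8-en-1-yl]benzene-1,3-diol
Conditions: MeMgI (8 equiv), Et2O stripped, neat, 160 °C, 1 h, Ar; then 1 M HCl, 0 °C
Reagents that add atoms: none
Why: Grignard-mediated aryl methyl ether cleavage (Mg-assisted SN2 at the O-methyl carbons) runs without protic or Lewis acid that could isomerise or hydrohalogenate the Z-alkene; the carbinol sits as an inert magnesium alkoxide, so C16 keeps its S configuration.

**Compound list**
1 | deca-1,9-diene | C=CCCCCCCC=C | starting material
2 | (S)-dec-9-en-2-ol | C[C@H](O)CCCCCCC=C | intermediate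
3 | 8-bromooct-1-ene | BrCCCCCCC=C | starting material
4 | 1-(bromomethyl)-3,5-dimethoxybenzene | COc1cc(CBr)cc(OC)c1 | starting material
5 | oct-7-enylmagnesium bromide | C=CCCCCCC[Mg]Br | intermediate
6 | 1,3-dimethoxy-5-(non-8-en-1-yl)benzene | COc1cc(CCCCCCCC=C)cc(OC)c1 | intermediate
7 | (2S,9Z)-17-(3,5-dimethoxyphenyl)heptadec-9-en-2-ol | C[C@H](O)CCCCCC/C=C\CCCCCCCc1cc(OC)cc(OC)c1 | intermediate
8 | Hansfordiol E, 5-[(8Z,16S)-16-hydroxyheptadec-8-en-1-yl]benzene-1,3-diol | C[C@H](O)CCCCCC/C=C\CCCCCCCc1cc(O)cc(O)c1 | target

**Totals**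
Total step count: 4. Longest linear sequence: 3 steps (1 → 2 → 7 → 8, or 3/4 → 6 → 7 → 8).

**Three steps most likely to fail**

Step 1 (the proposed new hydration). The risks are insufficient differentiation of CH3 from the alkyl chain (low ee), competing hydrofluorination, and dihydration. The fallback uses known chemistry, sets out from 1 and comes back at 2. Tsuji–Wacker mono-oxidation of 1 in threefold excess (PdCl2 cat., CuCl, O2, DMF/H2O, rt) gives dec-9-en-2-one F1. F1 is then reduced by a Prelog-selective alcohol dehydrogenase (ADH-A from Rhodococcus ruber, NADH, i-PrOH, pH 7.5 buffer, 30 °C) to the (S)-alcohol 2, typically in >99% ee for methyl alkyl ketones.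

Step 3 (Z-selective cross-metathesis). The risks are statistical homodimers, incomplete Z-selectivity and catalyst death. The fallback builds the alkene by a Wittig reaction, sets out from 6 and 2 and comes back at 7. Lemieux–Johnson cleavage of 6 (OsO4 cat., NaIO4, 2,6-lutidine, dioxane/H2O) gives 8-(3,5-dimethoxyphenyl)octanal F2. Ozonolysis of 2 with NaBH4 work-up gives (S)-nonane-1,8-diol F3. Primary-selective iodination of F3 (I2, PPh3, imidazole, 0 °C) gives (S)-9-iodononan-2-ol F4, and heating with PPh3 in MeCN gives [(S)-8-hydroxynonyl]triphenylphosphonium iodide F5. The salt-free ylide (NaHMDS 2.1 equiv, THF, −78 °C) is condensed with F2 to give 7 as the Z isomer.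

Step 4 (demethylation at 160 °C). The risks are stopping at the mono-methyl ether and thermal stress on the alkenol. The fallback moves the deprotection before the metathesis and switches to silyl ethers; it sets out from 6 and comes back at 8. BBr3 (CH2Cl2, −78 → 0 °C) on 6, which carries only a terminal alkene, gives 5-(non-8-en-1-yl)benzene-1,3-diol F6. TBSCl/imidazole/DMF gives 1,3-bis(tert-butyldimethylsilyloxy)-5-(non-8-en-1-yl)benzene F7. Z-selective cross-metathesis of F7 with 2 under the step 3 conditions gives (2S,9Z)-17-[3,5-bis(tert-butyldimethylsilyloxy)phenyl]heptadec-9-en-2-ol F8. TBAF in THF at 0 °C then releases 8.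

Further compounds
F1 | step 1 | dec-9-en-2-one | CC(=O)CCCCCCC=C
F2 | step 3 | 8-(3,5-dimethoxyphenyl)octanal | COc1cc(CCCCCCCC=O)cc(OC)c1
F3 | step 3 | (S)-nonane-1,8-diol | C[C@H](O)CCCCCCCO
F4 | step 3 | (S)-9-iodononan-2-ol | C[C@H](O)CCCCCCCI
F5 | step 3 | [(S)-8-hydroxynonyl]triphenylphosphonium iodide | C[C@H](O)CCCCCCC[P+](c1ccccc1)(c1ccccc1)c1ccccc1.[I-]
F6 | step 4 | 5-(non-8-en-1-yl)benzene-1,3-diol | Oc1cc(CCCCCCCC=C)cc(O)c1
F7 | step 4 | 1,3-bis(tert-butyldimethylsilyloxy)-5-(non-8-en-1-yl)benzene | CC(C)(C)[Si](C)(C)Oc1cc(CCCCCCCC=C)cc(O[Si](C)(C)C(C)(C)C)c1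
F8 | step 4 | (2S,9Z)-17-[3,5-bis(tert-butyldimethylsilyloxy)phenyl]heptadec-9-en-2-ol | C[C@H](O)CCCCCC/C=C\CCCCCCCc1cc(O[Si](C)(C)C(C)(C)C)cc(O[Si](C)(C)C(C)(C)C)c1
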